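**Retrosynthetic overview**

1. The target, an unsymmetrical 3,6-bis(indol-3-yl)-2,5-dimethoxy-1,4-benzoquinone with no stereocentre, is reached from its N-silyl/N-Boc derivative 26 by removal of the two nitrogen protecting groups.
2. The quinone ring of 26 is made last, by strain-releasing ring expansion of a temporary cyclobutenone: a 4-hydroxy-4-alkenylcyclobutenone opens to a dienylketene, closes to the six-membered ring and is oxidised.
3. The feature that allows this: numbering the quinone ring C1 to C6, the run C1(=O)–C2(indole Y)=C3(OMe)–C4(=O) has exactly the substitution of a 3-methoxy-4-arylcyclobutenedione, and C5(indole X)=C6(OMe) is an enol-ether C=C; the para carbonyls C1 and C4 become the ketene carbon and the carbinol carbon of the cyclobutenone.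
4. The two halves are joined at C4–C5 in the same flask: cyclobutenedione 13 (indole Y on a squarate core) and the β-methoxyvinyllithium 21 (indole X), made from 3-bromo-1-(triisopropylsilyl)indole through ketone 17, (Z)-enol triflate 19 and stannane 20.
5. Order of ring formation: the benzene ring of indole Y, both rings of indole X and the four-membered ring are bought; the pyrrole ring of indole Y is closed by Fischer indolisation (step 2); the quinone ring is closed last (step 9).

Key step: step 9

Remark: the target has no stereocentre and no configuration is specified for rotation about the indolyl–quinone bonds, so nothing stereochemical has to be controlled; squaric acid dichloride (10) is taken as a purchasable compound.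

Step 1
Reactants: 1 2,2-dimethylbut-3-enoic acid
Product: 2 3,3-dimethylpent-4-en-2-one
Conditions: MeLi (2.2 equiv), Et2O, 0 °C to rt; aq. HCl, 0 °C
Reagents that add atoms: methyllithium, [Li]C
Why: Addition of a second equivalent of methyllithium to the lithium carboxylate gives a gem-dialkoxide that collapses to the methyl ketone only on acidic work-up (carboxylic acid to methyl ketone conversion), the quaternary α-carbon preventing enolisation on that side.

Step 2
Reactants: 2 3,3-dimethylpent-4-en-2-one; 3 (2-bromophenyl)hydrazine hydrochloride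
Product: 5 7-bromo-2-(2-methylbut-3-en-2-yl)-1H-indole, via hydrazone 4 (not isolated)
Conditions: EtOH, 70 °C; then ZnCl2, toluene, 110 °C
Reagents that add atoms: none
Why: Fischer indole synthesis, in which the hydrazone can form an ene-hydrazine only through its methyl group (the other α-carbon is quaternary), so the [3,3]-sigmatropic shift to the one free ortho position and loss of ammonia should give the 2-substituted, C3-unsubstituted 7-bromoindole, ZnCl2 in an aprotic solvent being chosen to spare the monosubstituted alkene.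

Step 3
Reactants: 5 7-bromo-2-(2-methylbut-3-en-2-yl)-1H-indole; 6 1-bromo-3-methylbut-2-ene (prenyl bromide)
Product: 9 2-(2-methylbut-3-en-2-yl)-7-(3-methylbut-2-en-1-yl)-1H-indole (indole Y), via N-potassio bromoindole 7 (not isolated), via 7-lithio N-potassio indolide 8 (not isolated)
Conditions: KH, THF, 0 °C; t-BuLi (2 equiv), −78 °C; 6, −78 to 0 °C; H2O
Reagents that add atoms: none
Why: Bromine–lithium exchange on the N-metallated bromoindole followed by SN2 alkylation of the aryllithium at the primary carbon of prenyl bromide should install the C7 prenyl group, the potassium amide nitrogen being far less nucleophilic than the aryllithium and shielded by the tertiary C2 substituent.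

Step 4
Reactants: 9 indole Y; 10 3,4-dichlorocyclobut-3-ene-1,2-dione (squaric acid dichloride)
Product: 12 3-methoxy-4-[2-(2-methylbut-3-en-2-yl)-7-(3-methylbut-2-en-1-yl)-1H-indol-3-yl]cyclobut-3-ene-1,2-dione, via chlorocyclobutenedione 11 (not isolated)
Conditions: 2,6-di-tert-butylpyridine, Et2O, 0 °C to rt; then MeOH, Et3N, 0 °C to rt
Reagents that add atoms: methanol, CO
Why: Uncatalysed Friedel–Crafts-type addition–elimination of indole C3 at the vinylogous acid chloride stops at the mono-adduct because the remaining chloride becomes part of a push–pull system, and methanolysis of that chloride gives the vinylogous methyl ester, the hindered bases taking up HCl to protect the prenyl alkenes.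

Step 5
Reactants: 12 the N–H cyclobutenedione
Product: 13 tert-butyl 3-(2-methoxy-3,4-dioxocyclobut-1-en-1-yl)-2-(2-methylbut-3-en-2-yl)-7-(3-methylbut-2-en-1-yl)-1H-indole-1-carboxylate
Conditions: Boc2O, DMAP (cat.), MeCN, 40 °C
Reagents that add atoms: di-tert-butyl dicarbonate, CC(C)(C)OC(=O)OC(=O)OC(C)(C)C
Why: DMAP-catalysed N-acylation of the acidic, acylindole-type N–H removes the only acidic proton and weakens the donor character of the indole before the organolithium step.

Step 6
Reactants: 14 3-bromo-1-(triisopropylsilyl)-1H-indole; 15 N,2-dimethoxy-N-methylacetamide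
Product: 17 2-methoxy-1-[1-(triisopropylsilyl)-1H-indol-3-yl]ethan-1-one, via 3-lithioindole 16 (not isolated)
Conditions: t-BuLi (2 equiv), THF, −78 °C; then 15, −78 to 0 °C; AcOH
Reagents that add atoms: none
Why: Bromine–lithium exchange gives a 3-lithioindole that the bulky N-silyl group keeps from migrating to C2, and its acylation by the Weinreb amide stops at the ketone through the chelated tetrahedral intermediate.

Step 7
Reactants: 17 the methoxyacetyl ketone
Product: 19 (Z)-2-methoxy-1-[1-(triisopropylsilyl)-1H-indol-3-yl]ethenyl trifluoromethanesulfonate, via potassium enolate 18 (not isolated)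
Conditions: KN(SiMe3)2, THF, −78 °C; PhNTf2, −78 to 0 °C; aq. NH4Cl
Reagents that add atoms: N-phenylbis(trifluoromethanesulfonimide), O=S(=O)(N(c1ccccc1)S(=O)(=O)C(F)(F)F)C(F)(F)F
Why: Kinetic deprotonation of the aryl α-alkoxy ketone gives the (Z)-enolate (enolate oxygen cis to OMe, as is general for aryl ketone enolates and reinforced by chelation), and O-sulfonylation fixes this geometry in the enol triflate.

Step 8
Reactants: 19 the (Z)-enol triflate
Product: 20 3-[(Z)-2-methoxy-1-(trimethylstannyl)ethenyl]-1-(triisopropylsilyl)-1H-indole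
Conditions: Me3SnSnMe3, Pd(PPh3)4 (5 mol %), LiCl, THF, 65 °C
Reagents that add atoms: hexamethylditin, C[Sn](C)(C)[Sn](C)(C)C
Why: Palladium-catalysed stannylation of an enol triflate with a distannane (oxidative addition, tin-to-palladium transmetalation, reductive elimination) proceeds with retention of alkene geometry, so tin ends cis to the methoxy group.

Step 9
Reactants: 20 the (Z)-vinylstannane; 13 the N-Boc cyclobutenedione
Product: 26 2,5-dimethoxy-3-[1-(triisopropylsilyl)-1H-indol-3-yl]-6-[1-(tert-butoxycarbonyl)-2-(2-methylbut-3-en-2-yl)-7-(3-methylbut-2-en-1-yl)-1H-indol-3-yl]-1,4-benzoquinone, via vinyllithium 21 (not isolated), via hydroxycyclobutenone 22 (not isolated), via dienylketene 23 (not isolated), via cyclohexadienone 24 (not isolated), via hydroquinone 25 (not isolated)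
Conditions: 20, MeLi, THF, −78 °C; 13, −78 °C; AcOH; solvent switch to toluene, 105 °C; then Ag2O, rt
Reagents that add atoms: none
Why: Tin–lithium exchange with retention gives vinyllithium 21 (lithium cis to OMe and chelated by it), which adds 1,2 to the carbonyl of 13 that is flanked by the methoxy-bearing carbon to give 22; on heating, conrotatory 4π ring opening of the strained cyclobutenone gives dienylketene 23, 6π-electrocyclisation gives 24, enolisation gives hydroquinone 25, and Ag2O oxidises it to quinone 26. The closest known reaction type is the thermal ring expansion of 4-alkenyl-4-hydroxycyclobutenones derived from squarate cyclobutenediones (Moore–Liebeskind quinone synthesis), here run without isolating the adduct. The six-membered ring is closed by a thermally allowed disrotatory 6π-electrocyclisation that joins the ketene carbon to the CH(OMe) terminus, driven by the release of cyclobutene strain and the following aromatisation. No stereocentre remains: the carbinol carbon of 22 and the sp3 carbon of 24 are formed racemic and are destroyed by ring opening and enolisation. The selectivity needed is the site of the 1,2-addition, which fixes the para relation of the two indoles and of the two methoxy groups; it is secured because the other carbonyl is a vinylogous ester deactivated by the methoxy group and screened by the bulky indolyl group. Outward rotation of the hydroxyl donor on ring opening places the alkenyl group cis to the ketene as the closure requires, and −78 °C with the cis-OMe chelate guards the vinyllithium against loss of lithium methoxide.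

Step 10
Reactants: 26 the N-silyl, N-Boc quinone
Product: 28 2,5-dimethoxy-3-(1H-indol-3-yl)-6-[2-(2-methylbut-3-en-2-yl)-7-(3-methylbut-2-en-1-yl)-1H-indol-3-yl]cyclohexa-2,5-diene-1,4-dione (target), via N-Boc quinone 27 (not isolated)
Conditions: TBAF, AcOH, THF, 0 °C; then K2CO3, MeOH, 0 °C to rt
Reagents that add atoms: none
Why: Buffered fluoride cleaves the N–Si bond and carbonate-promoted methanolysis removes the activated N-Boc carbamate (standard N-desilylation and N-Boc methanolysis of indoles), methoxide exchange at the methoxyquinone carbons being degenerate and no acid being present to touch the prenyl and 1,1-dimethylallyl groups.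

**Compound list**

1 | 2,2-dimethylbut-3-enoic acid | C=CC(C)(C)C(=O)O | starting material
2 | 3,3-dimethylpent-4-en-2-one | CC(=O)C(C)(C)C=C | intermediate
3 | (2-bromophenyl)hydrazine hydrochloride | NNc1ccccc1Br.Cl | starting material
4 | 1-(2-bromophenyl)-2-(3,3-dimethylpent-4-en-2-ylidene)hydrazine (hydrazone, not isolated) | C=CC(C)(C)C(C)=NNc1ccccc1Br | intermediate
5 | 7-bromo-2-(2-methylbut-3-en-2-yl)-1H-indole | C=CC(C)(C)c1cc2cccc(Br)c2[nH]1 | intermediate
6 | 1-bromo-3-methylbut-2-ene | CC(C)=CCBr | starting material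
7 | potassium 7-bromo-2-(2-methylbut-3-en-2-yl)indol-1-ide (not isolated) | C=CC(C)(C)c1cc2cccc(Br)c2n1[K] | intermediate
8 | 7-lithio-1-potassio-2-(2-methylbut-3-en-2-yl)indole (not isolated) | C=CC(C)(C)c1cc2cccc([Li])c2n1[K] | intermediate
9 | 2-(2-methylbut-3-en-2-yl)-7-(3-methylbut-2-en-1-yl)-1H-indole (indole Y) | C=CC(C)(C)c1cc2cccc(CC=C(C)C)c2[nH]1 | intermediate
10 | 3,4-dichlorocyclobut-3-ene-1,2-dione | O=C1C(=O)C(Cl)=C1Cl | starting material
11 | 3-chloro-4-[2-(2-methylbut-3-en-2-yl)-7-(3-methylbut-2-en-1-yl)-1H-indol-3-yl]cyclobut-3-ene-1,2-dione (not isolated) | O=C1C(=O)C(c2c(C(C)(C)C=C)[nH]c3c(CC=C(C)C)cccc23)=C1Cl | intermediate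
12 | 3-methoxy-4-[2-(2-methylbut-3-en-2-yl)-7-(3-methylbut-2-en-1-yl)-1H-indol-3-yl]cyclobut-3-ene-1,2-dione | COC1=C(c2c(C(C)(C)C=C)[nH]c3c(CC=C(C)C)cccc23)C(=O)C1=O | intermediate
13 | tert-butyl 3-(2-methoxy-3,4-dioxocyclobut-1-en-1-yl)-2-(2-methylbut-3-en-2-yl)-7-(3-methylbut-2-en-1-yl)-1H-indole-1-carboxylate | COC1=C(c2c(C(C)(C)C=C)n(C(=O)OC(C)(C)C)c3c(CC=C(C)C)cccc23)C(=O)C1=O | intermediate
14 | 3-bromo-1-(triisopropylsilyl)-1H-indole | CC(C)[Si](C(C)C)(C(C)C)n1cc(Br)c2ccccc21 | starting material
15 | N,2-dimethoxy-N-methylacetamide | COCC(=O)N(C)OC | starting material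
16 | 3-lithio-1-(triisopropylsilyl)-1H-indole (not isolated) | CC(C)[Si](C(C)C)(C(C)C)n1cc([Li])c2ccccc21 | intermediate
17 | 2-methoxy-1-[1-(triisopropylsilyl)-1H-indol-3-yl]ethan-1-one | COCC(=O)c1cn([Si](C(C)C)(C(C)C)C(C)C)c2ccccc12 | intermediate
18 | potassium (Z)-2-methoxy-1-[1-(triisopropylsilyl)-1H-indol-3-yl]ethen-1-olate (not isolated) | CO/C=C(\[O-])c1cn([Si](C(C)C)(C(C)C)C(C)C)c2ccccc12.[K+] | intermediate
19 | (Z)-2-methoxy-1-[1-(triisopropylsilyl)-1H-indol-3-yl]ethenyl trifluoromethanesulfonate | CO/C=C(\OS(=O)(=O)C(F)(F)F)c1cn([Si](C(C)C)(C(C)C)C(C)C)c2ccccc12 | intermediate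
20 | 3-[(Z)-2-methoxy-1-(trimethylstannyl)ethenyl]-1-(triisopropylsilyl)-1H-indole | CO/C=C(\[Sn](C)(C)C)c1cn([Si](C(C)C)(C(C)C)C(C)C)c2ccccc12 | intermediate
21 | [(E)-2-methoxy-1-[1-(triisopropylsilyl)-1H-indol-3-yl]ethenyl]lithium, lithium cis to OMe (not isolated) | CO/C=C(\[Li])c1cn([Si](C(C)C)(C(C)C)C(C)C)c2ccccc12 | intermediate
22 | tert-butyl 3-[3-hydroxy-2-methoxy-3-{(Z)-2-methoxy-1-[1-(triisopropylsilyl)-1H-indol-3-yl]ethenyl}-4-oxocyclobut-1-en-1-yl]-2-(2-methylbut-3-en-2-yl)-7-(3-methylbut-2-en-1-yl)-1H-indole-1-carboxylate, racemic (not isolated) | CO/C=C(\C1(O)C(OC)=C(c2c(C(C)(C)C=C)n(C(=O)OC(C)(C)C)c3c(CC=C(C)C)cccc23)C1=O)c1cn([Si](C(C)C)(C(C)C)C(C)C)c2ccccc12 | intermediate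
23 | (3Z,5Z)-4-hydroxy-3,6-dimethoxy-2-[N-Boc indole Y-3-yl]-5-[1-(triisopropylsilyl)-1H-indol-3-yl]hexa-1,3,5-trien-1-one, dienylketene (not isolated) | O=C=C(c1c(C(C)(C)C=C)n(C(=O)OC(C)(C)C)c2c(CC=C(C)C)cccc12)/C(OC)=C(/O)\C(c1cn([Si](C(C)C)(C(C)C)C(C)C)c2ccccc12)=C/OC | intermediate
24 | 4-hydroxy-3,6-dimethoxy-2-[N-Boc indole Y-3-yl]-5-[1-(triisopropylsilyl)-1H-indol-3-yl]cyclohexa-2,4-dien-1-one, racemic (not isolated) | COC1C(=O)C(c2c(C(C)(C)C=C)n(C(=O)OC(C)(C)C)c3c(CC=C(C)C)cccc23)=C(OC)C(O)=C1c1cn([Si](C(C)C)(C(C)C)C(C)C)c2ccccc12 | intermediate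
25 | 2,5-dimethoxy-3-[1-(triisopropylsilyl)-1H-indol-3-yl]-6-[N-Boc indole Y-3-yl]benzene-1,4-diol (not isolated) | COc1c(O)c(-c2c(C(C)(C)C=C)n(C(=O)OC(C)(C)C)c3c(CC=C(C)C)cccc23)c(OC)c(O)c1-c1cn([Si](C(C)C)(C(C)C)C(C)C)c2ccccc12 | intermediate
26 | 2,5-dimethoxy-3-[1-(triisopropylsilyl)-1H-indol-3-yl]-6-[1-(tert-butoxycarbonyl)-2-(2-methylbut-3-en-2-yl)-7-(3-methylbut-2-en-1-yl)-1H-indol-3-yl]-1,4-benzoquinone | COC1=C(c2cn([Si](C(C)C)(C(C)C)C(C)C)c3ccccc23)C(=O)C(OC)=C(c2c(C(C)(C)C=C)n(C(=O)OC(C)(C)C)c3c(CC=C(C)C)cccc23)C1=O | intermediate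
27 | 2,5-dimethoxy-3-(1H-indol-3-yl)-6-[1-(tert-butoxycarbonyl)-2-(2-methylbut-3-en-2-yl)-7-(3-methylbut-2-en-1-yl)-1H-indol-3-yl]-1,4-benzoquinone (not isolated) | COC1=C(c2c[nH]c3ccccc23)C(=O)C(OC)=C(c2c(C(C)(C)C=C)n(C(=O)OC(C)(C)C)c3c(CC=C(C)C)cccc23)C1=O | intermediate
28 | 2,5-dimethoxy-3-(1H-indol-3-yl)-6-[2-(2-methylbut-3-en-2-yl)-7-(3-methylbut-2-en-1-yl)-1H-indol-3-yl]cyclohexa-2,5-diene-1,4-dione | C=CC(C)(C)c1[nH]c2c(CC=C(C)C)cccc2c1C1=C(OC)C(=O)C(c2c[nH]c3ccccc23)=C(OC)C1=O | target

**Step count and risks**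

Total steps: 10. Longest linear sequence: 7 (steps 1, 2, 3, 4, 5, 9, 10); steps 6 to 8 form the second branch.

Steps most likely to fail:

Step 9. The β-methoxyvinyllithium may lose lithium methoxide (after cis/trans isomerisation at the lithiated carbon) before it adds to the dione, or the dienylketene may be diverted before the six-membered ring closes. The fallback keeps the ring expansion but joins indole X afterwards. It sets out from 13 and 16. Dione 13 is treated at −78 °C with lithium methoxyethynide F1 (from chloroacetaldehyde dimethyl acetal and three equivalents of LiNEt2), and Bu3SnCl is then added to give the 4-(methoxyethynyl)-4-(tributylstannyloxy)cyclobutenone F2. Heating F2 in toluene at 100 °C should give, by the same electrocyclic opening, closure onto the alkyne and oxygen-to-carbon tin shift (Moore rearrangement in its stannyl variant), the 3-(tributylstannyl)-2,5-dimethoxyquinone F3. Lithioindole 16 is quenched with I2 to 3-iodo-1-(triisopropylsilyl)indole F4. Stille coupling of F3 with F4 (Pd2(dba)3, tri(2-furyl)phosphine, CuI, DMF) comes back to the route at 26.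

Step 5. Acylation of the nitrogen flanked by the tertiary C2 substituent and the C7 prenyl group may stall, or the ambident anion may be acylated on oxygen. The fallback uses a small, more electrophilic acyl donor on the preformed sodium salt and carries a methyl carbamate in place of Boc. It sets out from 12. NaH in THF at 0 °C followed by methyl chloroformate should give the N-methoxycarbonyl dione F5. Union of F5 with 21 under the conditions of step 9 should pass through hydroxycyclobutenone F6, dienylketene F7, cyclohexadienone F8 and hydroquinone F9 to the N-silyl N-methoxycarbonyl quinone F10. Under the conditions of step 10, fluoride gives the N-methoxycarbonyl quinone F11, and K2CO3 in MeOH then removes the carbamate, coming back to the route at 28.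

Step 2. The [3,3] shift of a hydrazone that can enolise only through its methyl group needs forcing acid, under which the 1,1-dimethylallyl group may isomerise or cyclise, or bromine may be lost. The fallback builds the pyrrole ring from an alkyne. It sets out from 2. LDA in THF at −78 °C followed by ClP(O)(OEt)2 gives the enol phosphate F12, and further LDA (2.2 equiv) eliminates diethyl phosphate to give 3,3-dimethylpent-1-en-4-yne F13. Sonogashira coupling of F13 with 2-bromo-6-iodoaniline at the C–I bond (PdCl2(PPh3)2, CuI, Et3N) gives 2-bromo-6-(3,3-dimethylpent-4-en-1-yn-1-yl)aniline F14. KOt-Bu in NMP at rt closes the ring by 5-endo-dig hydroamination and comes back to the route at 5.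

Further compounds
F1 | step 9 | lithium methoxyethynide | [Li]C#COC
F2 | step 9 | tert-butyl 3-[2-methoxy-3-(methoxyethynyl)-4-oxo-3-[(tributylstannyl)oxy]cyclobut-1-en-1-yl]-2-(2-methylbut-3-en-2-yl)-7-(3-methylbut-2-en-1-yl)-1H-indole-1-carboxylate | COC#CC1(O[Sn](CCCC)(CCCC)CCCC)C(OC)=C(c2c(C(C)(C)C=C)n(C(=O)OC(C)(C)C)c3c(CC=C(C)C)cccc23)C1=O
F3 | step 9 | 2,5-dimethoxy-3-(tributylstannyl)-6-[1-(tert-butoxycarbonyl)-2-(2-methylbut-3-en-2-yl)-7-(3-methylbut-2-en-1-yl)-1H-indol-3-yl]-1,4-benzoquinone | COC1=C([Sn](CCCC)(CCCC)CCCC)C(=O)C(OC)=C(c2c(C(C)(C)C=C)n(C(=O)OC(C)(C)C)c3c(CC=C(C)C)cccc23)C1=O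
F4 | step 9 | 3-iodo-1-(triisopropylsilyl)-1H-indole | CC(C)[Si](C(C)C)(C(C)C)n1cc(I)c2ccccc21
F5 | step 5 | methyl 3-(2-methoxy-3,4-dioxocyclobut-1-en-1-yl)-2-(2-methylbut-3-en-2-yl)-7-(3-methylbut-2-en-1-yl)-1H-indole-1-carboxylate | COC1=C(c2c(C(C)(C)C=C)n(C(=O)OC)c3c(CC=C(C)C)cccc23)C(=O)C1=O
F6 | step 5 | methyl 3-[3-hydroxy-2-methoxy-3-{(Z)-2-methoxy-1-[1-(triisopropylsilyl)-1H-indol-3-yl]ethenyl}-4-oxocyclobut-1-en-1-yl]-2-(2-methylbut-3-en-2-yl)-7-(3-methylbut-2-en-1-yl)-1H-indole-1-carboxylate (racemic) | CO/C=C(\C1(O)C(OC)=C(c2c(C(C)(C)C=C)n(C(=O)OC)c3c(CC=C(C)C)cccc23)C1=O)c1cn([Si](C(C)C)(C(C)C)C(C)C)c2ccccc12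
F7 | step 5 | (3Z,5Z)-4-hydroxy-3,6-dimethoxy-2-[1-(methoxycarbonyl) indole Y-3-yl]-5-[1-(triisopropylsilyl)-1H-indol-3-yl]hexa-1,3,5-trien-1-one | O=C=C(c1c(C(C)(C)C=C)n(C(=O)OC)c2c(CC=C(C)C)cccc12)/C(OC)=C(/O)\C(c1cn([Si](C(C)C)(C(C)C)C(C)C)c2ccccc12)=C/OC
F8 | step 5 | 4-hydroxy-3,6-dimethoxy-2-[1-(methoxycarbonyl) indole Y-3-yl]-5-[1-(triisopropylsilyl)-1H-indol-3-yl]cyclohexa-2,4-dien-1-one (racemic) | COC1C(=O)C(c2c(C(C)(C)C=C)n(C(=O)OC)c3c(CC=C(C)C)cccc23)=C(OC)C(O)=C1c1cn([Si](C(C)C)(C(C)C)C(C)C)c2ccccc12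
F9 | step 5 | 2,5-dimethoxy-3-[1-(triisopropylsilyl)-1H-indol-3-yl]-6-[1-(methoxycarbonyl) indole Y-3-yl]benzene-1,4-diol | COc1c(O)c(-c2c(C(C)(C)C=C)n(C(=O)OC)c3c(CC=C(C)C)cccc23)c(OC)c(O)c1-c1cn([Si](C(C)C)(C(C)C)C(C)C)c2ccccc12
F10 | step 5 | 2,5-dimethoxy-3-[1-(triisopropylsilyl)-1H-indol-3-yl]-6-[1-(methoxycarbonyl)-2-(2-methylbut-3-en-2-yl)-7-(3-methylbut-2-en-1-yl)-1H-indol-3-yl]-1,4-benzoquinone | COC1=C(c2cn([Si](C(C)C)(C(C)C)C(C)C)c3ccccc23)C(=O)C(OC)=C(c2c(C(C)(C)C=C)n(C(=O)OC)c3c(CC=C(C)C)cccc23)C1=O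
F11 | step 5 | 2,5-dimethoxy-3-(1H-indol-3-yl)-6-[1-(methoxycarbonyl)-2-(2-methylbut-3-en-2-yl)-7-(3-methylbut-2-en-1-yl)-1H-indol-3-yl]-1,4-benzoquinone | COC1=C(c2c[nH]c3ccccc23)C(=O)C(OC)=C(c2c(C(C)(C)C=C)n(C(=O)OC)c3c(CC=C(C)C)cccc23)C1=O
F12 | step 2 | diethyl 3,3-dimethylpenta-1,4-dien-2-yl phosphate | C=CC(C)(C)C(=C)OP(=O)(OCC)OCC
F13 | step 2 | 3,3-dimethylpent-1-en-4-yne | C=CC(C)(C)C#C
F14 | step 2 | 2-bromo-6-(3,3-dimethylpent-4-en-1-yn-1-yl)aniline | Nc1c(Br)cccc1C#CC(C)(C)C=C
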